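The pyranone ring of the 3-hydroxyisoflavanone is disconnected at O1–C8a and C4–C4a. Ring A carries O1 and the C4 carbonyl on the adjacent carbons C8a and C4a, with the C5 oxygen next to C4a; this is the pattern left by a 3-alkoxybenzyne that has taken up an oxygen nucleophile and an acyl group. One fluoride-triggered operation therefore unites a 3,5-dioxygenated aryne with a β-hydroxy ester, forming the aryl ether and the aryl ketone and closing ring C. The precursor, ethyl (S)-3-hydroxy-2-(methoxymethoxy)-2-arylpropanoate 12, already holds the quaternary C3 stereocentre, the prenylated ring B and all protecting groups; it comes from aryllithium addition to diethyl ketomalonate and enzymatic desymmetrisation.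

Key step: step 10

Assumption: pig liver esterase is taken to hydrolyse the pro-R ethoxycarbonyl group of malonate 9 and so to give the (S)-half-ester 10; this sense cannot be predicted with certainty and is to be confirmed on 10 before the route proceeds.

Step 1
Reactants: 1 4-bromo-3-methoxyphenol
Product: 2 1-bromo-2-methoxy-4-(methoxymethoxy)benzene
Conditions: MOMCl, i-Pr2NEt, CH2Cl2, 0 °C → rt
Reagents that add atoms: chloromethyl methyl ether (MOMCl), COCCl
Why: O-alkylation of the phenol with MOMCl and a hindered amine base (Williamson-type ether formation) is routine, leaves the aryl bromide untouched and installs the ortho-directing group used in step 2.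

Step 2
Reactants: 2 1-bromo-2-methoxy-4-(methoxymethoxy)benzene; 3 prenyl bromide (1-bromo-3-methylbut-2-ene)
Product: 5 1-bromo-2-methoxy-4-(methoxymethoxy)-3-(3-methylbut-2-en-1-yl)benzene, via aryllithium 4 (not isolated)
Conditions: LiTMP (from TMPH, n-BuLi), THF, −78 °C; then cat. CuBr·SMe2, 3, −78 → 0 °C
Reagents that add atoms: none
Why: In this directed ortho-metalation the hydrogen flanked by OMe and OMOM is the most acidic one on the ring and the non-nucleophilic amide base removes it without bromine–lithium exchange (the doubly oxygen-flanked aryllithium is the most stable lithio isomer, so halogen migration has no driving force), after which copper-catalysed allylation with prenyl bromide should give the linear prenyl arene.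

Step 3
Reactants: 5 1-bromo-2-methoxy-4-(methoxymethoxy)-3-(3-methylbut-2-en-1-yl)benzene; 6 diethyl ketomalonate (diethyl 2-oxopropanedioate)
Product: 9 diethyl 2-(methoxymethoxy)-2-[2-methoxy-4-(methoxymethoxy)-3-(3-methylbut-2-en-1-yl)phenyl]propanedioate, via aryllithium 7 (not isolated), via lithium alkoxide 8 (not isolated)
Conditions: n-BuLi, THF, −78 °C; cannulate into 6, THF, −78 °C; then MOMCl, DMPU, −78 °C → rt
Reagents that add atoms: chloromethyl methyl ether (MOMCl), COCCl
Why: Bromine–lithium exchange at −78 °C is faster than deprotonation of the benzylic-allylic CH2, the aryllithium undergoes 1,2-addition to the highly electrophilic central carbonyl of the ketomalonate (inverse addition protects the ester groups) and the tertiary lithium alkoxide is O-alkylated in the same flask by MOMCl.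

Step 4
Reactants: 9 diethyl 2-(methoxymethoxy)-2-[2-methoxy-4-(methoxymethoxy)-3-(3-methylbut-2-en-1-yl)phenyl]propanedioate
Product: 10 (2S)-3-ethoxy-2-(methoxymethoxy)-2-[2-methoxy-4-(methoxymethoxy)-3-(3-methylbut-2-en-1-yl)phenyl]-3-oxopropanoic acid
Conditions: pig liver esterase, phosphate buffer pH 7.5, 10% DMSO, 25–30 °C; cold acidification to pH 4 (citric acid), extraction, used without heating
Reagents that add atoms: water, O
Why: Enzymatic desymmetrisation of a prochiral disubstituted malonate, in which the esterase hydrolyses one of the two enantiotopic ester groups and thereby sets the quaternary stereocentre (later C3), runs at neutral pH so that MOM ethers and the prenyl group are untouched, and it stops at the half-ester because the carboxylate is no longer accepted as a substrate.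

Step 5
Reactants: 10 (2S)-3-ethoxy-2-(methoxymethoxy)-2-[2-methoxy-4-(methoxymethoxy)-3-(3-methylbut-2-en-1-yl)phenyl]-3-oxopropanoic acid
Product: 12 ethyl (2S)-3-hydroxy-2-(methoxymethoxy)-2-[2-methoxy-4-(methoxymethoxy)-3-(3-methylbut-2-en-1-yl)phenyl]propanoate, via mixed anhydride 11 (not isolated)
Conditions: i-BuOCOCl, N-methylmorpholine, THF, −15 °C; then NaBH4, H2O, −15 → 0 °C
Reagents that add atoms: none
Why: Chemoselective reduction of a carboxylic acid through its mixed carbonic anhydride with NaBH4 should reduce only the activated acyl group at low temperature, leaving the hindered ethyl ester and the trisubstituted alkene (which rules out borane) intact, and the fully substituted stereocentre cannot epimerise.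

Step 6
Reactants: 13 5-methoxyresorcinol (5-methoxybenzene-1,3-diol)
Product: 14 3-methoxy-5-(methoxymethoxy)phenol
Conditions: MOMCl (1.0 equiv), i-Pr2NEt, THF, 0 °C → rt; chromatographic separation
Reagents that add atoms: chloromethyl methyl ether (MOMCl), COCCl
Why: Mono-O-alkylation of a symmetric diphenol with one equivalent of MOMCl is a simple statistical protection placed at the cheapest point of the branch, and the mono-ether is separable by chromatography.

Step 7
Reactants: 14 3-methoxy-5-(methoxymethoxy)phenol
Product: 15 3-methoxy-5-(methoxymethoxy)phenyl N-isopropylcarbamate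
Conditions: i-PrNCO, cat. Et3N, CH2Cl2, rt
Reagents that add atoms: isopropyl isocyanate, CC(C)N=C=O
Why: Base-catalysed addition of the phenol to the isocyanate (carbamoylation) gives the N-isopropyl carbamate, a strong ortho-directing group that can later be removed under mild non-acidic conditions.

Step 8
Reactants: 15 3-methoxy-5-(methoxymethoxy)phenyl N-isopropylcarbamate
Product: 19 5-methoxy-3-(methoxymethoxy)-2-(trimethylsilyl)phenyl N-isopropylcarbamate, via N-silyl carbamate 16 (not isolated), via lithiated carbamate 17 (not isolated), via bis-silyl carbamate 18 (not isolated)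
Conditions: TMSOTf, TMEDA, Et2O, 0 °C → rt; n-BuLi, TMEDA, −78 °C; TMSCl, −78 °C → rt; aq. NaHCO3 work-up
Reagents that add atoms: chlorotrimethylsilane, C[Si](C)(C)Cl
Why: Directed ortho-metalation of the carbamate after in situ N-silylation (Snieckus–Hoppe type) should take place ortho to the carbamate at the site that is also flanked by the chelating OMOM group and not by the weaker OMe director, the aryllithium is C-silylated by TMSCl and the N-silyl group is lost on aqueous work-up.

Step 9
Reactants: 19 5-methoxy-3-(methoxymethoxy)-2-(trimethylsilyl)phenyl N-isopropylcarbamate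
Product: 21 5-methoxy-3-(methoxymethoxy)-2-(trimethylsilyl)phenyl trifluoromethanesulfonate, via silyl phenol 20 (not isolated)
Conditions: Et2NH, DBU, MeCN, 40 °C; then PhNTf2, rt
Reagents that add atoms: N-phenylbis(trifluoromethanesulfonimide), O=S(=O)(N(c1ccccc1)S(=O)(=O)C(F)(F)F)C(F)(F)F
Why: Amine-mediated carbamate cleavage (E1cB loss of isopropyl isocyanate, trapped by diethylamine as a urea) frees the phenoxide, which is O-triflated in the same flask, and the non-acidic conditions preserve the MOM ether and the aryl–silicon bond.

Step 10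
Reactants: 12 ethyl (2S)-3-hydroxy-2-(methoxymethoxy)-2-[2-methoxy-4-(methoxymethoxy)-3-(3-methylbut-2-en-1-yl)phenyl]propanoate; 21 5-methoxy-3-(methoxymethoxy)-2-(trimethylsilyl)phenyl trifluoromethanesulfonate
Product: 23 (3S)-7-methoxy-3,5-bis(methoxymethoxy)-3-[2-methoxy-4-(methoxymethoxy)-3-(3-methylbut-2-en-1-yl)phenyl]-2,3-dihydro-4H-chromen-4-one, via aryne 22 (not isolated)
Conditions: CsF (4 equiv), 18-crown-6, THF, 0 °C → rt; 21 (1.5 equiv) added slowly
Reagents that add atoms: none
Why: Proposed new method: fluoride removes the silyl group of 21 and triflate departs to give aryne 22, while excess CsF turns the primary hydroxyl of 12 into its alkoxide (the proton is held as bifluoride); the alkoxide adds to the aryne carbon remote from the MOM-bearing carbon (O1–C8a) and the aryl anion thus placed next to that oxygen attacks the ethyl ester (C4–C4a), expelling ethoxide. The closest known reaction types are the fluoride-mediated annulation of ortho-hydroxyaryl esters with silylaryl triflates to xanthones and the insertion of arynes into the C–O bond of carboxylic acids; an aliphatic β-hydroxy ester has not been used in this way. The pyranone ring is closed in the second event, a 6-exo-trig acyl substitution that follows the intermolecular C–O bond formation. No stereocentre is formed; C3 is fully substituted, has no acidic hydrogen and none of its bonds is touched, so its configuration is carried through. The step needs regioselective attack on the aryne, secured by the inductive polarisation of the 3-alkoxyaryne by the MOM oxygen (nucleophile enters meta to it), and acylation faster than protonation of the aryl anion, favoured by the six-membered transition state, the aprotic medium and slow generation of the aryne.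

Step 11
Reactants: 23 (3S)-7-methoxy-3,5-bis(methoxymethoxy)-3-[2-methoxy-4-(methoxymethoxy)-3-(3-methylbut-2-en-1-yl)phenyl]-2,3-dihydro-4H-chromen-4-one
Product: 24 (3S)-3,5-dihydroxy-3-[4-hydroxy-2-methoxy-3-(3-methylbut-2-en-1-yl)phenyl]-7-methoxy-2,3-dihydro-4H-chromen-4-one (EANPDB:LEGU_00502)
Conditions: 3 M aq. HCl, MeOH, rt → 40 °C, monitored
Reagents that add atoms: none
Why: Acid-catalysed acetal cleavage in methanol should remove the two aryl MOM ethers and the tertiary alkyl MOM ether, and dilute acid near room temperature is chosen so that the ortho-prenylphenol does not cyclise to a chroman and the C3 carbinol, deactivated towards ionisation by the adjacent ketone, does not dehydrate.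

Compound list
1 | 4-bromo-3-methoxyphenol | COc1cc(O)ccc1Br | starting material
2 | 1-bromo-2-methoxy-4-(methoxymethoxy)benzene | COCOc1ccc(Br)c(OC)c1 | intermediate
3 | prenyl bromide (1-bromo-3-methylbut-2-ene) | CC(C)=CCBr | starting material
4 | [3-bromo-2-methoxy-6-(methoxymethoxy)phenyl]lithium (not isolated) | [Li]c1c(OC)c(Br)ccc1OCOC | intermediate
5 | 1-bromo-2-methoxy-4-(methoxymethoxy)-3-(3-methylbut-2-en-1-yl)benzene | COCOc1ccc(Br)c(OC)c1CC=C(C)C | intermediate
6 | diethyl ketomalonate (diethyl 2-oxopropanedioate) | CCOC(=O)C(=O)C(=O)OCC | starting material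
7 | [2-methoxy-4-(methoxymethoxy)-3-(3-methylbut-2-en-1-yl)phenyl]lithium (not isolated) | [Li]c1ccc(OCOC)c(CC=C(C)C)c1OC | intermediate
8 | lithium 1,3-diethoxy-2-[2-methoxy-4-(methoxymethoxy)-3-(3-methylbut-2-en-1-yl)phenyl]-1,3-dioxopropan-2-olate (not isolated) | [Li+].[O-]C(C(=O)OCC)(C(=O)OCC)c1ccc(OCOC)c(CC=C(C)C)c1OC | intermediate
9 | diethyl 2-(methoxymethoxy)-2-[2-methoxy-4-(methoxymethoxy)-3-(3-methylbut-2-en-1-yl)phenyl]propanedioate | CCOC(=O)C(OCOC)(C(=O)OCC)c1ccc(OCOC)c(CC=C(C)C)c1OC | intermediate
10 | (2S)-3-ethoxy-2-(methoxymethoxy)-2-[2-methoxy-4-(methoxymethoxy)-3-(3-methylbut-2-en-1-yl)phenyl]-3-oxopropanoic acid | OC(=O)[C@@](OCOC)(c1ccc(OCOC)c(CC=C(C)C)c1OC)C(=O)OCC | intermediate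
11 | mixed isobutyl carbonic anhydride of acid 10, ethyl (2R)-3-[(isobutoxycarbonyl)oxy]-2-(methoxymethoxy)-2-[2-methoxy-4-(methoxymethoxy)-3-(3-methylbut-2-en-1-yl)phenyl]-3-oxopropanoate (same spatial arrangement as 10; descriptor changes by priority only; not isolated) | CC(C)COC(=O)OC(=O)[C@@](OCOC)(c1ccc(OCOC)c(CC=C(C)C)c1OC)C(=O)OCC | intermediate
12 | ethyl (2S)-3-hydroxy-2-(methoxymethoxy)-2-[2-methoxy-4-(methoxymethoxy)-3-(3-methylbut-2-en-1-yl)phenyl]propanoate | OC[C@@](OCOC)(c1ccc(OCOC)c(CC=C(C)C)c1OC)C(=O)OCC | intermediate
13 | 5-methoxyresorcinol (5-methoxybenzene-1,3-diol) | COc1cc(O)cc(O)c1 | starting material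
14 | 3-methoxy-5-(methoxymethoxy)phenol | COCOc1cc(O)cc(OC)c1 | intermediate
15 | 3-methoxy-5-(methoxymethoxy)phenyl N-isopropylcarbamate | CC(C)NC(=O)Oc1cc(OC)cc(OCOC)c1 | intermediate
16 | 3-methoxy-5-(methoxymethoxy)phenyl N-isopropyl-N-(trimethylsilyl)carbamate (not isolated) | CC(C)N([Si](C)(C)C)C(=O)Oc1cc(OC)cc(OCOC)c1 | intermediate
17 | 2-lithio-5-methoxy-3-(methoxymethoxy)phenyl N-isopropyl-N-(trimethylsilyl)carbamate (not isolated) | CC(C)N([Si](C)(C)C)C(=O)Oc1cc(OC)cc(OCOC)c1[Li] | intermediate
18 | 5-methoxy-3-(methoxymethoxy)-2-(trimethylsilyl)phenyl N-isopropyl-N-(trimethylsilyl)carbamate (not isolated) | CC(C)N([Si](C)(C)C)C(=O)Oc1cc(OC)cc(OCOC)c1[Si](C)(C)C | intermediate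
19 | 5-methoxy-3-(methoxymethoxy)-2-(trimethylsilyl)phenyl N-isopropylcarbamate | CC(C)NC(=O)Oc1cc(OC)cc(OCOC)c1[Si](C)(C)C | intermediate
20 | 5-methoxy-3-(methoxymethoxy)-2-(trimethylsilyl)phenol (not isolated) | COCOc1cc(OC)cc(O)c1[Si](C)(C)C | intermediate
21 | 5-methoxy-3-(methoxymethoxy)-2-(trimethylsilyl)phenyl trifluoromethanesulfonate | COc1cc(OCOC)c([Si](C)(C)C)c(OS(=O)(=O)C(F)(F)F)c1 | intermediate
22 | 5-methoxy-3-(methoxymethoxy)-1,2-didehydrobenzene (aryne; not isolated) | COC1=CC#CC(OCOC)=C1 | intermediate
23 | (3S)-7-methoxy-3,5-bis(methoxymethoxy)-3-[2-methoxy-4-(methoxymethoxy)-3-(3-methylbut-2-en-1-yl)phenyl]-2,3-dihydro-4H-chromen-4-one | COc1cc(OCOC)c2c(c1)OC[C@@](OCOC)(c1ccc(OCOC)c(CC=C(C)C)c1OC)C2=O | intermediate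
24 | (3S)-3,5-dihydroxy-3-[4-hydroxy-2-methoxy-3-(3-methylbut-2-en-1-yl)phenyl]-7-methoxy-2,3-dihydro-4H-chromen-4-one | COc1cc(O)c2c(c1)OC[C@@](O)(c1ccc(O)c(CC=C(C)C)c1OC)C2=O | target

Total step count: 11. Longest linear sequence: 7 (steps 1–5, 10, 11); the aryne precursor branch (steps 6–9) joins at step 10.

Steps most likely to fail

1. Step 10 (aryne annulation).
What may go wrong: the aryl anion may be protonated before it reaches the hindered ester, so that the sequence stops at the open aryl ether. The alkoxide may lose formaldehyde by retro-aldol cleavage. Ethoxide and fluoride may consume the aryne.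
Fallback (known chemistry), setting out from 12 and 19 and returning at 23: ipso-iododesilylation of 19 with ICl (CH2Cl2, −78 °C) should give 2-iodo-5-methoxy-3-(methoxymethoxy)phenyl N-isopropylcarbamate F1. Carbamate cleavage (Et2NH, DBU, MeCN) then gives 2-iodo-5-methoxy-3-(methoxymethoxy)phenol F2. Mitsunobu etherification of F2 with alcohol 12 (PPh3, DIAD, toluene) forms the O1–C8a bond in ethyl (2S)-3-[2-iodo-5-methoxy-3-(methoxymethoxy)phenoxy]-2-(methoxymethoxy)-2-[2-methoxy-4-(methoxymethoxy)-3-(3-methylbut-2-en-1-yl)phenyl]propanoate F3. Iodine–magnesium exchange (i-PrMgCl·LiCl, THF, −40 °C → rt) then gives the arylmagnesium chloride F4, which closes onto the ester in a Parham-type cyclisation to 23.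

2. Step 4 (enzymatic desymmetrisation).
What may go wrong: the hindered aryl(alkoxy)malonate may be hydrolysed slowly or with poor discrimination between the enantiotopic esters. The opposite enantiotopic group may be preferred. The half-acid may decarboxylate on handling.
Fallback, setting out from 9 and returning at 12: zinc-catalysed enantioselective desymmetrising hydrosilylation of the malonate (ZnEt2, a chiral pipecolinol-derived tetradentate phenol ligand of the appropriate handedness, a hydrosilane, then mild work-up) reduces one enantiotopic ester group directly to the primary alcohol. This reaction type is known for fully substituted malonic esters. It bypasses 10 and 11 and makes no new compound.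

3. Step 2 (amide-base metalation of the bromoarene).
What may go wrong: deprotonation by LiTMP may be incomplete, or bromine may scramble between aryllithium and aryl bromide before the allylation.
Fallback, setting out from prenyl bromide 3 and commercial 4-chloro-3-methoxyphenol F5 and returning at aryllithium 7 of step 3: MOM protection gives 1-chloro-2-methoxy-4-(methoxymethoxy)benzene F6. Because the C–Cl bond does not exchange, ordinary n-BuLi (THF, 0 °C) can be used for ortho-lithiation to [3-chloro-2-methoxy-6-(methoxymethoxy)phenyl]lithium F7. Prenylation of F7 with 3 (cat. CuBr·SMe2) gives 1-chloro-2-methoxy-4-(methoxymethoxy)-3-(3-methylbut-2-en-1-yl)benzene F8. Reductive lithiation (lithium 4,4'-di-tert-butylbiphenylide, THF, −78 °C) then delivers 7, which is carried through step 3 as written.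

Further compounds
F1 | step 10 | 2-iodo-5-methoxy-3-(methoxymethoxy)phenyl N-isopropylcarbamate | CC(C)NC(=O)Oc1cc(OC)cc(OCOC)c1I
F2 | step 10 | 2-iodo-5-methoxy-3-(methoxymethoxy)phenol | COCOc1cc(OC)cc(O)c1I
F3 | step 10 | ethyl (2S)-3-[2-iodo-5-methoxy-3-(methoxymethoxy)phenoxy]-2-(methoxymethoxy)-2-[2-methoxy-4-(methoxymethoxy)-3-(3-methylbut-2-en-1-yl)phenyl]propanoate | COCOc1cc(OC)cc(OC[C@@](OCOC)(c2ccc(OCOC)c(CC=C(C)C)c2OC)C(=O)OCC)c1I
F4 | step 10 | arylmagnesium chloride derived from F3 by iodine–magnesium exchange | COCOc1cc(OC)cc(OC[C@@](OCOC)(c2ccc(OCOC)c(CC=C(C)C)c2OC)C(=O)OCC)c1[Mg]Cl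
F0 | step 4 | none | none
F5 | step 2 | 4-chloro-3-methoxyphenol | COc1cc(O)ccc1Cl
F6 | step 2 | 1-chloro-2-methoxy-4-(methoxymethoxy)benzene | COCOc1ccc(Cl)c(OC)c1
F7 | step 2 | [3-chloro-2-methoxy-6-(methoxymethoxy)phenyl]lithium | [Li]c1c(OC)c(Cl)ccc1OCOC
F8 | step 2 | 1-chloro-2-methoxy-4-(methoxymethoxy)-3-(3-methylbut-2-en-1-yl)benzene | COCOc1ccc(Cl)c(OC)c1CC=C(C)C
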